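## The problem

The target **28** is a 2‑oxaspiro[4.5]decane. A γ‑lactone (ring B: C1, O2, C3, C4, C5) and a 4‑acetoxycyclohex‑2‑enone (ring A: C5, C6 ketone, C7=C8, C9 acetoxy carbon, C10) share the all‑carbon quaternary atom C5. C1 also carries a (1E,4E)‑6‑hydroxy‑2,6‑dimethylhepta‑1,4‑dienyl chain (C1' to C7'). Three stereocentres must be set: C5 (R), its neighbour C1 (R), and C9 (S), which lies 1,3 to C5 across ring A with its oxygen on the same ring face as the C1 branch. C1 and C5 are vicinal and can be made together, stereospecifically, from one alkene. C9 cannot be reached in that event, but an oxygen on C1 is placed to deliver a reagent to the correct face of ring A afterwards. The fragile parts are the γ‑acetoxy enone (an allylic acetate, sensitive to base and to zerovalent palladium), the lactone C1–O bond (allylic once the chain is attached), the skipped diene (prone to conjugation and to any electrophilic oxidant) and the tertiary allylic alcohol (ionizes in acid). The chain therefore has to come last. The enabling feature is that C1(OH)–C5–C6(=O) is a β‑hydroxy ketone with an all‑carbon α‑centre, and the ring bond C5–C10 can be read as C10 having moved from C6 to C5. This is the retron of a semipinacol rearrangement of the 2,3‑epoxy alcohol C6(OH)–C5(–O–)C1, in which a cyclopent‑3‑enol expands to ring A.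

## Retrosynthesis

**C3'–C4' (side chain).** The target **28** is cut between the allylic CH2 and the distal alkene, giving the allylic methyl carbonate **25** and the (E)‑alkenylstannane **27** (one step from **26**). A cut at C1–C1' would leave the C1 stereocentre to a late carbonyl addition beside a quaternary carbon. A cut at C1'=C2' with the whole chain would need a non‑stabilized ylide with poor E control. The chosen cut lets the skipped diene and the tertiary alcohol appear only in the last step. It asks zerovalent palladium to ionize the primary carbonate and leave the lactone C1–O bond and the C9 acetate alone.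

**C1'=C2'.** Carbonate **25** comes from alcohol **24**, which comes from enal **23**, made by Wittig olefination of aldehyde **21** with the stabilized formyl ylide **22**. The E geometry is fixed here. The formyl ylide is preferred to an ester ylide because an aldehyde, unlike an enoate, can be reduced beside the enone, lactone and acetate. Aldehyde **21** comes from alcohol **20** and its silyl ether **19**, so C1' is carried through the route as a protected hydroxymethyl group.

**Ring‑A oxygenation and the lactone.** The C9 acetate and the C7=C8 enone of **19** are traced to the β,γ‑epoxy ketone **17** (eliminative opening, then acetylation). The lactone of **17** comes from the 1,4‑diol **15** by oxidative lactonization, and **15** from the bis‑silyl ether **14**. The epoxide of **14** is placed on the C8=C9 alkene of **13** under direction of the free C1 hydroxyl, which sits on the face where the C9 oxygen is needed. This order keeps the only free hydroxyl of **13** as the directing group and ties it up as the lactone before base is used.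

**C5–C10 (key step).** The β‑hydroxy ketone **13** is cut at C5–C10 and C10 is returned to C6, giving the epoxy cyclopentenol **12**. Against an aldol or alkylation at C5, this makes the quaternary centre by a stereospecific 1,2‑shift whose outcome is dictated by the epoxide. Against a cyclization, it closes ring A with no regiochemical choice, since both ring CH2 groups of **12** lead to the same product. C1 carries a silyloxymethyl group rather than an alkenyl ester, for three reasons:
- a vinyl epoxide could ionize at C1;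
- the C1 hydroxyl of **13** would direct oxidation to an allylic side‑chain alkene before ring A;
- an enoate could not be reduced late.

**The epoxide and the five‑membered ring.** Cyclopentenol **12** comes from the diallyl carbinol **11** by ring‑closing metathesis, and **11** from the Z‑alkene **10** by Shi epoxidation. Epoxidizing before ring closure means the chiral dioxirane meets a trisubstituted alkene beside two monosubstituted ones, not beside a cis‑disubstituted cyclopentene. The reaction must set both C5 and C1 as the (2R,3R)‑oxirane.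

**The Z‑alkene.** Silyl ether **10** comes from diol **9**, and **9** from the butenolide **7** and two equivalents of allylmagnesium bromide **8**. The lactone ring of **7** forces the carbinol carbon (C6) and C1' to be cis, which is the geometry the epoxide needs and the harder one to obtain in an open chain. The two allyl groups supply C7 to C10.

**The butenolide.** Butenolide **7** comes from the (Z)‑iodo alcohol **6** by carbonylative lactonization. **6** comes from the propargylic alcohol **4** by hydroxyl‑directed trans‑hydroalumination and iodination, **4** from the silyl ether **2** by hydroxymethylation, and **2** from but‑3‑yn‑1‑ol **1**.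

## Roads not taken

**Alternative 1:** The cut is the C9–O bond together with the desymmetrization of ring A. The achiral diene acid **A1** (from Birch reductive alkylation of benzoic acid) is treated with an electrophilic bromine source and a cinchona‑alkaloid catalyst. One enantiotopic alkene is brominated, and the carboxylate closes anti onto C9 to give the bridged bromolactone **A2**, making C5 stereogenic.
- Merits: ring A and the quaternary carbon come from an aromatic ring in two steps, and the bridge enforces the cis relation between the C9 oxygen and the C1 carbon. In this respect it is better than the chosen plan, which relies on a directed epoxidation (step 10).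
- Weak points: the lactone carbonyl of **A2** is C1 at the wrong oxidation level. It must be reduced to the aldehyde and the chain added there, so C1 is set by addition next to a quaternary carbon under uncertain substrate control. Bromine must be removed from C10, two carboxyl groups must be told apart, the lactone must be re‑formed onto C3, and C6 must be oxidized with transposition of the C6=C7 alkene.
- Comparison: the chosen plan sets against the secure C5/C9 relation of **A2** the fact that C1 and C5 come from one stereospecific event and that ring A reaches its final oxidation pattern through an epoxide opening.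

**Alternative 2:** The cut is C5–C6 and C9–C10. 2‑Methoxyfuran **A3** and the 2‑substituted acrolein **A4** undergo a catalysed exo [4+2] cycloaddition, and the oxa‑bridged ketal opens in the same flask to the hydroxy enone aldehyde **A5**.
- Merits: it is by far the shortest way to ring A. The quaternary centre, the enone and the C9 hydroxyl arrive in one step with a matched regiochemistry (the unsubstituted furan terminus bonds to the acrolein CH2).
- Weak points: furan cycloadditions are reversible, so exo/endo and facial control for a 2‑substituted acrolein must hold under conditions that also open the bridge. **A5** is a non‑enolizable β‑keto aldehyde, open to deformylation by nucleophiles. C1 is again left to an addition to a neopentyl aldehyde flanked by two similar ring branches.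
- Comparison: in step count this road is clearly better for ring A. The chosen plan is longer but sets C1 relative to C5 by mechanism, not by a late diastereoselective addition.

**Alternative 3:** The cut is C1–C1' and the lactone C–O bond. The alkenylchromium reagent from the (E)‑alkenyl iodide **A7** (chromium‑mediated, nickel‑catalysed) adds to the aldehyde ester **A6**, and the alkoxide closes ring B on the C3 ester to give the silyl ether **A8**.
- Merits: it is the most convergent endgame. The whole chain arrives in one piece under conditions that tolerate ketone, ester and enone, and only desilylation and acetylation remain.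
- Weak points: the C1 stereocentre is created in the coupling itself. Its sense depends on the conformation of an α‑quaternary β‑keto aldehyde, with chelated and non‑chelated pathways leading to opposite epimers. The enantioenriched aldehyde **A6** must first be made by something like Alternative 2.
- Comparison: the chosen plan needs four late steps for what this road does in one. It sets against this that the lactone carbinol configuration is already in place before the chain is built.

Key step: step 9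

## Route

Remark: ring atoms are numbered as in the first section. The CIP letters at C1 and C5 change along the route only because substituent priorities change; neither centre is touched after step 9.

Remark: the D‑fructose‑derived Shi ketone is assumed to attack **10** with its usual facial sense for trisubstituted alkenes (the sense that turns 1‑phenylcyclohexene into its (R,R)‑oxide). With the vinylic hydrogen as reference, this gives the (2R,3R)‑oxirane.

Step 1
Reactants: 1 but‑3‑yn‑1‑ol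
Product: 2 tert‑butyl(but‑3‑yn‑1‑yloxy)dimethylsilane
Conditions: TBSCl, imidazole, DMF, 0 °C → rt
Reagents that add atoms: tert‑butyldimethylsilyl chloride, CC(C)(C)[Si](C)(C)Cl
Why: Standard silylation of a primary alcohol; the TBS ether tolerates the organolithium, hydride and Grignard reagents that follow.

Step 2
Reactants: 2 tert‑butyl(but‑3‑yn‑1‑yloxy)dimethylsilane
Product: 4 5‑[(tert‑butyldimethylsilyl)oxy]pent‑2‑yn‑1‑ol, via lithium acetylide 3 (not isolated)
Conditions: n‑BuLi, THF, −78 °C; (CH2O)n, −78 °C → rt; then H2O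
Reagents that add atoms: paraformaldehyde (as formaldehyde), C=O
Why: Acetylide addition to formaldehyde (alkynylation); it installs C1' and the propargylic hydroxyl that directs the next step.

Step 3
Reactants: 4 5‑[(tert‑butyldimethylsilyl)oxy]pent‑2‑yn‑1‑ol
Product: 6 (2Z)‑5‑[(tert‑butyldimethylsilyl)oxy]‑3‑iodopent‑2‑en‑1‑ol, via sodium alkenylaluminate 5 (not isolated)
Conditions: NaAlH2(OCH2CH2OMe)2 (Red‑Al), THF, 0 °C → rt; then I2, −78 → 0 °C; then H2O
Reagents that add atoms: iodine, II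
Why: Hydroxyl‑directed trans‑hydroalumination of a propargylic alcohol and iododealumination with retention; the five‑membered cyclic aluminate places aluminium, then iodine, on C3 cis to the CH2OH group, which fixes the Z geometry.

Step 4
Reactants: 6 (2Z)‑5‑[(tert‑butyldimethylsilyl)oxy]‑3‑iodopent‑2‑en‑1‑ol
Product: 7 3‑{2‑[(tert‑butyldimethylsilyl)oxy]ethyl}furan‑2(5H)‑one
Conditions: CO (1 atm), PdCl2(PPh3)2 (cat.), K2CO3, THF, 25–40 °C
Reagents that add atoms: carbon monoxide, [C-]#[O+]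
Why: Palladium‑catalysed carbonylative lactonization of a (Z)‑3‑iodoallylic alcohol (oxidative addition, CO insertion, capture of the acylpalladium by the cis hydroxyl); the ring locks the future C6 and C1' cis.

Step 5
Reactants: 7 3‑{2‑[(tert‑butyldimethylsilyl)oxy]ethyl}furan‑2(5H)‑one; 8 allylmagnesium bromide
Product: 9 (2Z)‑3‑{2‑[(tert‑butyldimethylsilyl)oxy]ethyl}‑4‑(prop‑2‑en‑1‑yl)hepta‑2,6‑diene‑1,4‑diol
Conditions: 8 (3 equiv), THF/Et2O, −78 → 0 °C; then H2O
Reagents that add atoms: none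
Why: Double Grignard addition to a lactone; allylmagnesium halides add 1,2 even to unsaturated esters, ring opening frees the primary allylic alcohol, and the alkene geometry is carried over from the ring.

Step 6
Reactants: 9 (2Z)‑3‑{2‑[(tert‑butyldimethylsilyl)oxy]ethyl}‑4‑(prop‑2‑en‑1‑yl)hepta‑2,6‑diene‑1,4‑diol
Product: 10 (5Z)‑7‑[(tert‑butyldiphenylsilyl)oxy]‑5‑{2‑[(tert‑butyldimethylsilyl)oxy]ethyl}‑4‑(prop‑2‑en‑1‑yl)hepta‑1,5‑dien‑4‑ol
Conditions: TBDPSCl, imidazole, CH2Cl2, 0 °C
Reagents that add atoms: tert‑butyldiphenylsilyl chloride, CC(C)(C)[Si](Cl)(c1ccccc1)c1ccccc1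
Why: Selective silylation of the primary hydroxyl beside the hindered tertiary one; the TBDPS ether is stable to Lewis acid and can be kept while the primary TBS ether is removed.

Step 7
Reactants: 10 (5Z)‑7‑[(tert‑butyldiphenylsilyl)oxy]‑5‑{2‑[(tert‑butyldimethylsilyl)oxy]ethyl}‑4‑(prop‑2‑en‑1‑yl)hepta‑1,5‑dien‑4‑ol
Product: 11 4‑[(2R,3R)‑3‑{[(tert‑butyldiphenylsilyl)oxy]methyl}‑2‑{2‑[(tert‑butyldimethylsilyl)oxy]ethyl}oxiran‑2‑yl]hepta‑1,6‑dien‑4‑ol
Conditions: Shi ketone (D‑fructose‑derived, 0.3 equiv), Oxone (2KHSO5·KHSO4·K2SO4), K2CO3, Bu4NHSO4 (cat.), aq. Na2B4O7 buffer, MeCN/CH2(OMe)2, 0 °C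
Reagents that add atoms: Oxone (potassium peroxymonosulfate), [K+].[O-]S(=O)(=O)OO
Why: Shi asymmetric epoxidation by a chiral dioxirane; the trisubstituted alkene should react well ahead of the two monosubstituted allyl termini, and the spiro transition state with the single vinylic hydrogen next to the catalyst ketal delivers oxygen to one face, setting C5 and C1 together as the (2R,3R)‑oxirane from the Z‑alkene.

Step 8
Reactants: 11 4‑[(2R,3R)‑3‑{[(tert‑butyldiphenylsilyl)oxy]methyl}‑2‑{2‑[(tert‑butyldimethylsilyl)oxy]ethyl}oxiran‑2‑yl]hepta‑1,6‑dien‑4‑ol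
Product: 12 1‑[(2R,3R)‑3‑{[(tert‑butyldiphenylsilyl)oxy]methyl}‑2‑{2‑[(tert‑butyldimethylsilyl)oxy]ethyl}oxiran‑2‑yl]cyclopent‑3‑en‑1‑ol
Conditions: second‑generation Grubbs catalyst (H2IMes)(PCy3)Cl2Ru=CHPh (3 mol%), CH2Cl2, 40 °C
Reagents that add atoms: none
Why: Ring‑closing metathesis of a 4,4‑disubstituted hepta‑1,6‑diene to a cyclopentene; free tertiary alcohols, epoxides and silyl ethers are tolerated.

Step 9
Reactants: 12 1‑[(2R,3R)‑3‑{[(tert‑butyldiphenylsilyl)oxy]methyl}‑2‑{2‑[(tert‑butyldimethylsilyl)oxy]ethyl}oxiran‑2‑yl]cyclopent‑3‑en‑1‑ol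
Product: 13 (6R)‑6‑[(1S)‑2‑[(tert‑butyldiphenylsilyl)oxy]‑1‑hydroxyethyl]‑6‑{2‑[(tert‑butyldimethylsilyl)oxy]ethyl}cyclohex‑3‑en‑1‑one
Conditions: ZnBr2 (1.2 equiv), CH2Cl2, 0 °C → rt
Reagents that add atoms: none
Why: ZnBr2 binds the epoxide oxygen and the carbinol, the tertiary C5–O bond lengthens, and one ring CH2 of the cyclopentenol shifts from C6 to C5 anti to the departing oxygen while C6–O becomes the carbonyl. This is the semipinacol rearrangement of a 2,3‑epoxy alcohol, the known route from tertiary epoxy carbinols to β‑hydroxy ketones with α‑quaternary centres, including one‑carbon ring expansion of cycloalkanols. Ring A is closed by this 1,2‑alkyl shift and not by a cyclization: the five‑membered carbinol ring takes up C5 and becomes the six‑membered ketone through the new bond C5–C10. The quaternary centre C5 is formed with inversion at the epoxide carbon, so its configuration follows from the oxirane of step 7, and C1 keeps its oxygen and its configuration. The two ring CH2 groups are diastereotopic but constitutionally equivalent, so either migration gives the same product. The step needs opening at C5 and not at C1, and a carbon shift and not a hydride shift from C1. C5 is tertiary and next to the electron‑releasing carbinol, C1 is secondary and bears an inductively withdrawing silyloxymethyl group and no π system, and the developing C6 oxocarbenium makes the carbon shift the fastest way to quench the cation. Mild anhydrous conditions should keep the C8=C9 alkene out of conjugation and both silyl ethers in place.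

Step 10
Reactants: 13 (6R)‑6‑[(1S)‑2‑[(tert‑butyldiphenylsilyl)oxy]‑1‑hydroxyethyl]‑6‑{2‑[(tert‑butyldimethylsilyl)oxy]ethyl}cyclohex‑3‑en‑1‑one
Product: 14 (1R,4S,6S)‑4‑[(1S)‑2‑[(tert‑butyldiphenylsilyl)oxy]‑1‑hydroxyethyl]‑4‑{2‑[(tert‑butyldimethylsilyl)oxy]ethyl}‑7‑oxabicyclo[4.1.0]heptan‑3‑one
Conditions: VO(acac)2 (5 mol%), t‑BuOOH, CH2Cl2, 0 °C → rt
Reagents that add atoms: tert‑butyl hydroperoxide, CC(C)(C)OO
Why: Hydroxyl‑directed vanadium/peroxide epoxidation of a bishomoallylic alcohol; the C1 vanadate ester delivers oxygen to the ring face that carries the carbinol branch, so the epoxide (and later the C9 oxygen) is cis to C1, and an unactivated alkene does not react without the tether.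

Step 11
Reactants: 14 (1R,4S,6S)‑4‑[(1S)‑2‑[(tert‑butyldiphenylsilyl)oxy]‑1‑hydroxyethyl]‑4‑{2‑[(tert‑butyldimethylsilyl)oxy]ethyl}‑7‑oxabicyclo[4.1.0]heptan‑3‑one
Product: 15 (1R,4S,6S)‑4‑[(1S)‑2‑[(tert‑butyldiphenylsilyl)oxy]‑1‑hydroxyethyl]‑4‑(2‑hydroxyethyl)‑7‑oxabicyclo[4.1.0]heptan‑3‑one
Conditions: HF·pyridine, pyridine, THF, 0 °C
Reagents that add atoms: none
Why: Selective cleavage of a primary TBS ether beside the more robust primary TBDPS ether; buffered HF·pyridine should spare the epoxide and the ketone.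

Step 12
Reactants: 15 (1R,4S,6S)‑4‑[(1S)‑2‑[(tert‑butyldiphenylsilyl)oxy]‑1‑hydroxyethyl]‑4‑(2‑hydroxyethyl)‑7‑oxabicyclo[4.1.0]heptan‑3‑one
Product: 17 (1S,5R,8R,9S)‑1‑{[(tert‑butyldiphenylsilyl)oxy]methyl}‑8,9‑epoxy‑2‑oxaspiro[4.5]decane‑3,6‑dione, via spirolactol 16 (not isolated)
Conditions: TEMPO (cat.), PhI(OAc)2 (2.5 equiv), CH2Cl2, rt
Reagents that add atoms: none
Why: TEMPO/PhI(OAc)2 oxidative lactonization of a 1,4‑diol; the primary alcohol is oxidized first, the aldehyde closes with the hindered C1 hydroxyl to the five‑membered lactol, and a second oxidation gives the γ‑lactone (ring B).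

Step 13
Reactants: 17 (1S,5R,8R,9S)‑1‑{[(tert‑butyldiphenylsilyl)oxy]methyl}‑8,9‑epoxy‑2‑oxaspiro[4.5]decane‑3,6‑dione
Product: 19 (1S,5R,9S)‑1‑{[(tert‑butyldiphenylsilyl)oxy]methyl}‑3,6‑dioxo‑2‑oxaspiro[4.5]dec‑7‑en‑9‑yl acetate, via hydroxy enone 18 (not isolated)
Conditions: Et3N, CH2Cl2, 0 °C → rt; then Ac2O, DMAP (cat.), 0 °C
Reagents that add atoms: acetic anhydride, CC(=O)OC(C)=O
Why: Base‑mediated eliminative opening of a β,γ‑epoxy ketone (E1cB): deprotonation at C7 and cleavage of the C8–O bond give the C7=C8 enone and the C9 alcohol with its configuration unchanged, and the alcohol is acetylated in the same flask.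

Step 14
Reactants: 19 (1S,5R,9S)‑1‑{[(tert‑butyldiphenylsilyl)oxy]methyl}‑3,6‑dioxo‑2‑oxaspiro[4.5]dec‑7‑en‑9‑yl acetate
Product: 20 (1S,5R,9S)‑1‑(hydroxymethyl)‑3,6‑dioxo‑2‑oxaspiro[4.5]dec‑7‑en‑9‑yl acetate
Conditions: HF·pyridine, THF, 0 °C → rt
Reagents that add atoms: none
Why: Fluoride cleavage of the TBDPS ether under mildly acidic conditions that spare the acetate, the lactone and the enone.

Step 15
Reactants: 20 (1S,5R,9S)‑1‑(hydroxymethyl)‑3,6‑dioxo‑2‑oxaspiro[4.5]dec‑7‑en‑9‑yl acetate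
Product: 21 (1S,5R,9S)‑1‑formyl‑3,6‑dioxo‑2‑oxaspiro[4.5]dec‑7‑en‑9‑yl acetate
Conditions: Dess–Martin periodinane, CH2Cl2, 0 °C → rt
Reagents that add atoms: none
Why: Dess–Martin oxidation of a primary alcohol to the aldehyde under neutral conditions that should not enolize the α‑acyloxy aldehyde.

Step 16
Reactants: 21 (1S,5R,9S)‑1‑formyl‑3,6‑dioxo‑2‑oxaspiro[4.5]dec‑7‑en‑9‑yl acetate; 22 2‑(triphenylphosphoranylidene)propanal
Product: 23 (1R,5R,9S)‑1‑[(1E)‑2‑methyl‑3‑oxoprop‑1‑en‑1‑yl]‑3,6‑dioxo‑2‑oxaspiro[4.5]dec‑7‑en‑9‑yl acetate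
Conditions: 22 (1.3 equiv), toluene, 70 °C
Reagents that add atoms: none
Why: Wittig olefination with a stabilized ylide gives the (E)‑trisubstituted enal (C1 trans to C3'); the ylide is too weakly nucleophilic to attack the hindered ring ketone and too weakly basic to epimerize C1.

Step 17
Reactants: 23 (1R,5R,9S)‑1‑[(1E)‑2‑methyl‑3‑oxoprop‑1‑en‑1‑yl]‑3,6‑dioxo‑2‑oxaspiro[4.5]dec‑7‑en‑9‑yl acetate
Product: 24 (1R,5R,9S)‑1‑[(1E)‑3‑hydroxy‑2‑methylprop‑1‑en‑1‑yl]‑3,6‑dioxo‑2‑oxaspiro[4.5]dec‑7‑en‑9‑yl acetate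
Conditions: NaBH4 (0.3 equiv), EtOH/CH2Cl2, −78 °C
Reagents that add atoms: none
Why: Chemoselective 1,2‑reduction of an aldehyde beside a ketone with borohydride at low temperature; the unhindered enal is far more electrophilic than the α‑quaternary ring enone, and lactone and acetate are inert.

Step 18
Reactants: 24 (1R,5R,9S)‑1‑[(1E)‑3‑hydroxy‑2‑methylprop‑1‑en‑1‑yl]‑3,6‑dioxo‑2‑oxaspiro[4.5]dec‑7‑en‑9‑yl acetate
Product: 25 (1R,5R,9S)‑1‑{(1E)‑3‑[(methoxycarbonyl)oxy]‑2‑methylprop‑1‑en‑1‑yl}‑3,6‑dioxo‑2‑oxaspiro[4.5]dec‑7‑en‑9‑yl acetate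
Conditions: ClCO2Me, pyridine, CH2Cl2, 0 °C
Reagents that add atoms: methyl chloroformate, COC(=O)Cl
Why: Carbonate formation at the only free hydroxyl; the primary allylic carbonate becomes the most easily ionized allylic C–O bond in the molecule.

Step 19
Reactants: 26 2‑methylbut‑3‑yn‑2‑ol
Product: 27 (3E)‑2‑methyl‑4‑(tributylstannyl)but‑3‑en‑2‑ol
Conditions: Bu3SnH, PdCl2(PPh3)2 (2 mol%), THF, 0 °C → rt
Reagents that add atoms: tributyltin hydride, CCCC[SnH](CCCC)CCCC
Why: Palladium‑catalysed syn‑hydrostannation of a terminal alkyne; the bulky tertiary carbinol sends tin to the terminal carbon, giving the (E)‑alkenylstannane.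

Step 20
Reactants: 25 (1R,5R,9S)‑1‑{(1E)‑3‑[(methoxycarbonyl)oxy]‑2‑methylprop‑1‑en‑1‑yl}‑3,6‑dioxo‑2‑oxaspiro[4.5]dec‑7‑en‑9‑yl acetate; 27 (3E)‑2‑methyl‑4‑(tributylstannyl)but‑3‑en‑2‑ol
Product: 28 (1R,5R,9S)‑1‑[(1E,4E)‑6‑hydroxy‑2,6‑dimethylhepta‑1,4‑dien‑1‑yl]‑3,6‑dioxo‑2‑oxaspiro[4.5]dec‑7‑en‑9‑yl acetate
Conditions: Pd2(dba)3 (5 mol%), LiCl, DMF, 25–40 °C
Reagents that add atoms: none
Why: Stille coupling of an allylic carbonate through a π‑allylpalladium intermediate; zerovalent palladium ionizes the primary carbonate, the alkenyl group is transferred from tin with retention, and reductive elimination at the unsubstituted allyl terminus forms C3'–C4' while the syn π‑allyl keeps the E geometry of C1'=C2'.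

## Compound list

1 | but‑3‑yn‑1‑ol | C#CCCO | starting material
2 | tert‑butyl(but‑3‑yn‑1‑yloxy)dimethylsilane | C#CCCO[Si](C)(C)C(C)(C)C | intermediate
3 | lithium acetylide of 2 | [Li]C#CCCO[Si](C)(C)C(C)(C)C | intermediate
4 | 5‑[(tert‑butyldimethylsilyl)oxy]pent‑2‑yn‑1‑ol | OCC#CCCO[Si](C)(C)C(C)(C)C | intermediate
5 | sodium alkenylaluminate (cyclic 2,5‑dihydro‑1,2‑oxaaluminole ate complex with two 2‑methoxyethoxy ligands) | [Na+].COCCO[Al-]1(OCCOC)OCC=C1CCO[Si](C)(C)C(C)(C)C | intermediate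
6 | (2Z)‑5‑[(tert‑butyldimethylsilyl)oxy]‑3‑iodopent‑2‑en‑1‑ol | OC/C=C(\I)CCO[Si](C)(C)C(C)(C)C | intermediate
7 | 3‑{2‑[(tert‑butyldimethylsilyl)oxy]ethyl}furan‑2(5H)‑one | O=C1OCC=C1CCO[Si](C)(C)C(C)(C)C | intermediate
8 | allylmagnesium bromide | C=CC[Mg]Br | starting material
9 | (2Z)‑3‑{2‑[(tert‑butyldimethylsilyl)oxy]ethyl}‑4‑(prop‑2‑en‑1‑yl)hepta‑2,6‑diene‑1,4‑diol | OC/C=C(/CCO[Si](C)(C)C(C)(C)C)C(O)(CC=C)CC=C | intermediate
10 | (5Z)‑7‑[(tert‑butyldiphenylsilyl)oxy]‑5‑{2‑[(tert‑butyldimethylsilyl)oxy]ethyl}‑4‑(prop‑2‑en‑1‑yl)hepta‑1,5‑dien‑4‑ol | CC(C)(C)[Si](c1ccccc1)(c1ccccc1)OC/C=C(/CCO[Si](C)(C)C(C)(C)C)C(O)(CC=C)CC=C | intermediate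
11 | 4‑[(2R,3R)‑3‑{[(tert‑butyldiphenylsilyl)oxy]methyl}‑2‑{2‑[(tert‑butyldimethylsilyl)oxy]ethyl}oxiran‑2‑yl]hepta‑1,6‑dien‑4‑ol | C=CCC(O)(CC=C)[C@]1(CCO[Si](C)(C)C(C)(C)C)O[C@@H]1CO[Si](c1ccccc1)(c1ccccc1)C(C)(C)C | intermediate
12 | 1‑[(2R,3R)‑3‑{[(tert‑butyldiphenylsilyl)oxy]methyl}‑2‑{2‑[(tert‑butyldimethylsilyl)oxy]ethyl}oxiran‑2‑yl]cyclopent‑3‑en‑1‑ol | OC1(CC=CC1)[C@]2(CCO[Si](C)(C)C(C)(C)C)O[C@@H]2CO[Si](c3ccccc3)(c3ccccc3)C(C)(C)C | intermediate
13 | (6R)‑6‑[(1S)‑2‑[(tert‑butyldiphenylsilyl)oxy]‑1‑hydroxyethyl]‑6‑{2‑[(tert‑butyldimethylsilyl)oxy]ethyl}cyclohex‑3‑en‑1‑one | O=C1[C@@]([C@H](O)CO[Si](c2ccccc2)(c2ccccc2)C(C)(C)C)(CCO[Si](C)(C)C(C)(C)C)CC=CC1 | intermediate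
14 | (1R,4S,6S)‑4‑[(1S)‑2‑[(tert‑butyldiphenylsilyl)oxy]‑1‑hydroxyethyl]‑4‑{2‑[(tert‑butyldimethylsilyl)oxy]ethyl}‑7‑oxabicyclo[4.1.0]heptan‑3‑one (epoxide cis to the carbinol branch) | O=C1C[C@H]2O[C@H]2C[C@@]1(CCO[Si](C)(C)C(C)(C)C)[C@H](O)CO[Si](c3ccccc3)(c3ccccc3)C(C)(C)C | intermediate
15 | (1R,4S,6S)‑4‑[(1S)‑2‑[(tert‑butyldiphenylsilyl)oxy]‑1‑hydroxyethyl]‑4‑(2‑hydroxyethyl)‑7‑oxabicyclo[4.1.0]heptan‑3‑one | O=C1C[C@H]2O[C@H]2C[C@@]1(CCO)[C@H](O)CO[Si](c3ccccc3)(c3ccccc3)C(C)(C)C | intermediate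
16 | (1S,5R,8R,9S)‑1‑{[(tert‑butyldiphenylsilyl)oxy]methyl}‑8,9‑epoxy‑3‑hydroxy‑2‑oxaspiro[4.5]decan‑6‑one (lactol, both C3 epimers) | O=C1C[C@H]2O[C@H]2C[C@]13CC(O)O[C@@H]3CO[Si](c4ccccc4)(c4ccccc4)C(C)(C)C | intermediate
17 | (1S,5R,8R,9S)‑1‑{[(tert‑butyldiphenylsilyl)oxy]methyl}‑8,9‑epoxy‑2‑oxaspiro[4.5]decane‑3,6‑dione | O=C1C[C@H]2O[C@H]2C[C@]13CC(=O)O[C@@H]3CO[Si](c4ccccc4)(c4ccccc4)C(C)(C)C | intermediate
18 | (1S,5R,9S)‑1‑{[(tert‑butyldiphenylsilyl)oxy]methyl}‑9‑hydroxy‑2‑oxaspiro[4.5]dec‑7‑ene‑3,6‑dione | O[C@@H]1C=CC(=O)[C@@]2(CC(=O)O[C@@H]2CO[Si](c3ccccc3)(c3ccccc3)C(C)(C)C)C1 | intermediate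
19 | (1S,5R,9S)‑1‑{[(tert‑butyldiphenylsilyl)oxy]methyl}‑3,6‑dioxo‑2‑oxaspiro[4.5]dec‑7‑en‑9‑yl acetate | CC(=O)O[C@@H]1C=CC(=O)[C@@]2(CC(=O)O[C@@H]2CO[Si](c3ccccc3)(c3ccccc3)C(C)(C)C)C1 | intermediate
20 | (1S,5R,9S)‑1‑(hydroxymethyl)‑3,6‑dioxo‑2‑oxaspiro[4.5]dec‑7‑en‑9‑yl acetate | CC(=O)O[C@@H]1C=CC(=O)[C@@]2(CC(=O)O[C@@H]2CO)C1 | intermediate
21 | (1S,5R,9S)‑1‑formyl‑3,6‑dioxo‑2‑oxaspiro[4.5]dec‑7‑en‑9‑yl acetate | CC(=O)O[C@@H]1C=CC(=O)[C@@]2(CC(=O)O[C@@H]2C=O)C1 | intermediate
22 | 2‑(triphenylphosphoranylidene)propanal | CC(C=O)=P(c1ccccc1)(c1ccccc1)c1ccccc1 | starting material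
23 | (1R,5R,9S)‑1‑[(1E)‑2‑methyl‑3‑oxoprop‑1‑en‑1‑yl]‑3,6‑dioxo‑2‑oxaspiro[4.5]dec‑7‑en‑9‑yl acetate | CC(=O)O[C@@H]1C=CC(=O)[C@@]2(CC(=O)O[C@@H]2/C=C(\C)C=O)C1 | intermediate
24 | (1R,5R,9S)‑1‑[(1E)‑3‑hydroxy‑2‑methylprop‑1‑en‑1‑yl]‑3,6‑dioxo‑2‑oxaspiro[4.5]dec‑7‑en‑9‑yl acetate | CC(=O)O[C@@H]1C=CC(=O)[C@@]2(CC(=O)O[C@@H]2/C=C(\C)CO)C1 | intermediate
25 | (1R,5R,9S)‑1‑{(1E)‑3‑[(methoxycarbonyl)oxy]‑2‑methylprop‑1‑en‑1‑yl}‑3,6‑dioxo‑2‑oxaspiro[4.5]dec‑7‑en‑9‑yl acetate | CC(=O)O[C@@H]1C=CC(=O)[C@@]2(CC(=O)O[C@@H]2/C=C(\C)COC(=O)OC)C1 | intermediate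
26 | 2‑methylbut‑3‑yn‑2‑ol | CC(C)(O)C#C | starting material
27 | (3E)‑2‑methyl‑4‑(tributylstannyl)but‑3‑en‑2‑ol | CCCC[Sn](CCCC)(CCCC)/C=C/C(C)(C)O | intermediate
28 | (1R,5R,9S)‑1‑[(1E,4E)‑6‑hydroxy‑2,6‑dimethylhepta‑1,4‑dien‑1‑yl]‑3,6‑dioxo‑2‑oxaspiro[4.5]dec‑7‑en‑9‑yl acetate (the dextrorotatory miliusane target) | CC(=O)O[C@@H]1C=CC(=O)[C@@]2(CC(=O)O[C@@H]2/C=C(\C)C/C=C/C(C)(C)O)C1 | target

## Step count and risks

Total: 20 steps. Longest linear sequence: 19 steps (steps 1–18 and 20, from but‑3‑yn‑1‑ol); step 19 is a one‑step side branch.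

**Step 9 (key step).** The most likely failure is that the C5 cation is quenched by a 1,2‑hydride shift from C1 (Meinwald‑type isomerization to a C1 ketone) instead of the ring‑carbon shift. The Lewis acid may also cleave the primary TBS ether or move the C8=C9 alkene into conjugation with the new ketone. All three would follow from a shift that is too slow under conditions mild enough for the product. Fallback: starting from **12**, the tertiary hydroxyl is silylated (TMSOTf, 2,6‑lutidine, CH2Cl2, −78 °C) to the trimethylsilyl ether of **12**, F1. The rearrangement is then run in its epoxy silyl ether form with TiCl4 in CH2Cl2 at −78 °C, where a silyloxocarbenium ion, not a zinc alkoxide, drives the carbon shift and the low temperature protects the β,γ‑enone. Loss of the trimethylsilyl group on aqueous work‑up returns the route at **13**.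

**Step 7.** Oxygen transfer to a hindered alkene bearing two allylic oxygens may be slow. Epoxidation of the allyl termini and oxidative decay of the catalyst then compete, and the bulky carbinol cis to the silyloxymethyl group may erode facial discrimination. Fallback: starting from diol **9**, a Sharpless asymmetric epoxidation directed by the primary allylic hydroxyl (Ti(OiPr)4, D‑(−)‑diethyl tartrate, t‑BuOOH, 4 Å sieves, CH2Cl2, −20 °C) gives the epoxy diol 4‑[(2R,3R)‑2‑{2‑[(tert‑butyldimethylsilyl)oxy]ethyl}‑3‑(hydroxymethyl)oxiran‑2‑yl]hepta‑1,6‑dien‑4‑ol, F2. This reaction touches only the allylic alkene. It is sensitive to the bulky cis substituent, so stoichiometric titanium and long reaction times are expected. Silylation of the primary hydroxyl (TBDPSCl, imidazole) rejoins the route at **11**.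

**Step 10.** The hindered secondary hydroxyl may bind vanadium poorly, so the bishomoallylic delivery is slow or not face‑selective. Fallback: starting from **13**, the steric bias of the spirolactone is used instead and C9 is corrected by inversion.
- The TBS ether is removed (HF·pyridine) to give the diol (6R)‑6‑[(1S)‑2‑[(tert‑butyldiphenylsilyl)oxy]‑1‑hydroxyethyl]‑6‑(2‑hydroxyethyl)cyclohex‑3‑en‑1‑one, F3.
- Oxidative lactonization (TEMPO, PhI(OAc)2) gives (1S,5R)‑1‑{[(tert‑butyldiphenylsilyl)oxy]methyl}‑2‑oxaspiro[4.5]dec‑8‑ene‑3,6‑dione, F4.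
- Peracid epoxidation (mCPBA, NaHCO3, CH2Cl2) from the face opposite the bulky C1 branch gives the (8S,9R)‑epoxide of F4, F5.
- Et3N opens it to the 9‑epi alcohol (1S,5R,9R)‑1‑{[(tert‑butyldiphenylsilyl)oxy]methyl}‑9‑hydroxy‑2‑oxaspiro[4.5]dec‑7‑ene‑3,6‑dione, F6.
- Mitsunobu esterification with acetic acid (PPh3, DIAD) inverts C9 and rejoins the route at **19**.

**Step 16.** The α‑acyloxy aldehyde may enolize (epimerization at C1) or sit as a hydrate while the weakly nucleophilic formyl ylide reacts slowly at the temperature it needs. Fallback: starting from **21**, a Nozaki–Hiyama–Kishi addition of 2‑bromopropene (CrCl2, catalytic NiCl2, DMF, rt; non‑basic) gives the allylic alcohol (1S,5R,9S)‑1‑(1‑hydroxy‑2‑methylprop‑2‑en‑1‑yl)‑3,6‑dioxo‑2‑oxaspiro[4.5]dec‑7‑en‑9‑yl acetate, F7, as either or both C1' epimers. Methyl chloroformate/pyridine converts it to the branched carbonate of F7, F8. Coupling with **27** under the conditions of step 20 passes through the same π‑allylpalladium intermediate as **25** and rejoins the route at **28**, bypassing steps 16–18.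

**Step 20.** Zerovalent palladium may also ionize the lactone C1–O bond (now allylic) or the C9 acetate, leading to epimerization at C1 or loss of acetate. A slow transmetalation would allow β‑hydride elimination of the π‑allyl to a diene. Fallback: starting from **24**, the C3'–C4' bond is made without an allylpalladium intermediate.
- Appel bromination (CBr4, PPh3) gives the allylic bromide (1R,5R,9S)‑1‑[(1E)‑3‑bromo‑2‑methylprop‑1‑en‑1‑yl]‑3,6‑dioxo‑2‑oxaspiro[4.5]dec‑7‑en‑9‑yl acetate, F9.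
- Copper‑catalysed coupling with alkyne **26** (CuI, K2CO3, NaI, DMF) gives the skipped enyne (1R,5R,9S)‑1‑[(1E)‑6‑hydroxy‑2,6‑dimethylhept‑1‑en‑4‑yn‑1‑yl]‑3,6‑dioxo‑2‑oxaspiro[4.5]dec‑7‑en‑9‑yl acetate, F10.
- Ruthenium‑catalysed trans‑hydrosilylation ([Cp*Ru(MeCN)3]PF6, (EtO)3SiH) gives the (4Z)‑4‑triethoxysilyl diene, F11.
- Protodesilylation (AgF, aq. THF/MeOH) gives the E‑alkene and rejoins the route at **28**.

## Further compounds

F1 | step 9 | {1‑[(2R,3R)‑3‑{[(tert‑butyldiphenylsilyl)oxy]methyl}‑2‑{2‑[(tert‑butyldimethylsilyl)oxy]ethyl}oxiran‑2‑yl]cyclopent‑3‑en‑1‑yl}oxy(trimethyl)silane | C[Si](C)(C)OC1(CC=CC1)[C@]2(CCO[Si](C)(C)C(C)(C)C)O[C@@H]2CO[Si](c3ccccc3)(c3ccccc3)C(C)(C)C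
F2 | step 7 | 4‑[(2R,3R)‑2‑{2‑[(tert‑butyldimethylsilyl)oxy]ethyl}‑3‑(hydroxymethyl)oxiran‑2‑yl]hepta‑1,6‑dien‑4‑ol | C=CCC(O)(CC=C)[C@]1(CCO[Si](C)(C)C(C)(C)C)O[C@@H]1CO
F3 | step 10 | (6R)‑6‑[(1S)‑2‑[(tert‑butyldiphenylsilyl)oxy]‑1‑hydroxyethyl]‑6‑(2‑hydroxyethyl)cyclohex‑3‑en‑1‑one | O=C1[C@@]([C@H](O)CO[Si](c2ccccc2)(c2ccccc2)C(C)(C)C)(CCO)CC=CC1
F4 | step 10 | (1S,5R)‑1‑{[(tert‑butyldiphenylsilyl)oxy]methyl}‑2‑oxaspiro[4.5]dec‑8‑ene‑3,6‑dione | O=C1CC=CC[C@]12CC(=O)O[C@@H]2CO[Si](c3ccccc3)(c3ccccc3)C(C)(C)C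
F5 | step 10 | (1S,5R,8S,9R)‑1‑{[(tert‑butyldiphenylsilyl)oxy]methyl}‑8,9‑epoxy‑2‑oxaspiro[4.5]decane‑3,6‑dione | O=C1C[C@@H]2O[C@@H]2C[C@]13CC(=O)O[C@@H]3CO[Si](c4ccccc4)(c4ccccc4)C(C)(C)C
F6 | step 10 | (1S,5R,9R)‑1‑{[(tert‑butyldiphenylsilyl)oxy]methyl}‑9‑hydroxy‑2‑oxaspiro[4.5]dec‑7‑ene‑3,6‑dione | O[C@H]1C=CC(=O)[C@@]2(CC(=O)O[C@@H]2CO[Si](c3ccccc3)(c3ccccc3)C(C)(C)C)C1
F7 | step 16 | (1S,5R,9S)‑1‑(1‑hydroxy‑2‑methylprop‑2‑en‑1‑yl)‑3,6‑dioxo‑2‑oxaspiro[4.5]dec‑7‑en‑9‑yl acetate | CC(=O)O[C@@H]1C=CC(=O)[C@@]2(CC(=O)O[C@@H]2C(O)C(C)=C)C1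
F8 | step 16 | (1S,5R,9S)‑1‑{1‑[(methoxycarbonyl)oxy]‑2‑methylprop‑2‑en‑1‑yl}‑3,6‑dioxo‑2‑oxaspiro[4.5]dec‑7‑en‑9‑yl acetate | CC(=O)O[C@@H]1C=CC(=O)[C@@]2(CC(=O)O[C@@H]2C(OC(=O)OC)C(C)=C)C1
F9 | step 20 | (1R,5R,9S)‑1‑[(1E)‑3‑bromo‑2‑methylprop‑1‑en‑1‑yl]‑3,6‑dioxo‑2‑oxaspiro[4.5]dec‑7‑en‑9‑yl acetate | CC(=O)O[C@@H]1C=CC(=O)[C@@]2(CC(=O)O[C@@H]2/C=C(\C)CBr)C1
F10 | step 20 | (1R,5R,9S)‑1‑[(1E)‑6‑hydroxy‑2,6‑dimethylhept‑1‑en‑4‑yn‑1‑yl]‑3,6‑dioxo‑2‑oxaspiro[4.5]dec‑7‑en‑9‑yl acetate | CC(=O)O[C@@H]1C=CC(=O)[C@@]2(CC(=O)O[C@@H]2/C=C(\C)CC#CC(C)(C)O)C1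
F11 | step 20 | (1R,5R,9S)‑1‑[(1E,4Z)‑6‑hydroxy‑2,6‑dimethyl‑4‑(triethoxysilyl)hepta‑1,4‑dien‑1‑yl]‑3,6‑dioxo‑2‑oxaspiro[4.5]dec‑7‑en‑9‑yl acetate | CC(=O)O[C@@H]1C=CC(=O)[C@@]2(CC(=O)O[C@@H]2/C=C(\C)C/C(=C/C(C)(C)O)[Si](OCC)(OCC)OCC)C1
A1 | alternative 1 | 1‑(2‑tert‑butoxy‑2‑oxoethyl)cyclohexa‑2,5‑diene‑1‑carboxylic acid | OC(=O)C1(CC(=O)OC(C)(C)C)C=CCC=C1
A2 | alternative 1 | tert‑butyl 2‑(8‑bromo‑7‑oxo‑6‑oxabicyclo[3.2.1]oct‑2‑en‑1‑yl)acetate (bridged bromolactone, single enantiomer as drawn) | O=C2O[C@@H]1CC=C[C@@]2(CC(=O)OC(C)(C)C)[C@H]1Br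
A3 | alternative 2 | 2‑methoxyfuran | COc1ccco1
A4 | alternative 2 | methyl 3‑formylbut‑3‑enoate | COC(=O)CC(=C)C=O
A5 | alternative 2 | methyl 2‑(1‑formyl‑5‑hydroxy‑2‑oxocyclohex‑3‑en‑1‑yl)acetate (hydroxyl cis to formyl, single enantiomer as drawn) | O[C@@H]1C=CC(=O)[C@@](C=O)(CC(=O)OC)C1
A6 | alternative 3 | methyl 2‑{5‑[(tert‑butyldimethylsilyl)oxy]‑1‑formyl‑2‑oxocyclohex‑3‑en‑1‑yl}acetate (silyloxy cis to formyl, single enantiomer as drawn) | CC(C)(C)[Si](C)(C)O[C@@H]1C=CC(=O)[C@@](C=O)(CC(=O)OC)C1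
A7 | alternative 3 | (3E,6E)‑7‑iodo‑2,6‑dimethylhepta‑3,6‑dien‑2‑ol | I/C=C(\C)C/C=C/C(C)(C)O
A8 | alternative 3 | (1R,5R,9S)‑9‑[(tert‑butyldimethylsilyl)oxy]‑1‑[(1E,4E)‑6‑hydroxy‑2,6‑dimethylhepta‑1,4‑dien‑1‑yl]‑2‑oxaspiro[4.5]dec‑7‑ene‑3,6‑dione | CC(C)(C)[Si](C)(C)O[C@@H]1C=CC(=O)[C@@]2(CC(=O)O[C@@H]2/C=C(\C)C/C=C/C(C)(C)O)C1
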